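- Start with an easy step: you have two flasks to compare, two earlier runs to read, and one subtraction to make.

| flask | free monomer | protic impurity | initiator | remark | time |
|---|---|---|---|---|---|
| elm | 0.68 M | 0.30 M | 15 mM | run made earlier |  |
| oak | 1.8 M | 0.30 M | 15 mM | run made earlier |  |
| red | 1.5 M | 0.300 M | 15 mM |  | 50 min |
| amber | 0.50 M | 0.300 M | 15 mM |  | 50 min |

| run | time / min | monomer in chains / % | free monomer / % |
|---|---|---|---|
| elm | 4.00 | 1.1 | 80.6 |
| elm | 8.00 | 0.9 | 70.7 |
| elm | 12.0 | 1.5 | 64.2 |
| elm | 15.0 | 3.1 | 60.8 |
| elm | 20.0 | 3.6 | 57.0 |
| elm | 25.0 | 5.4 | 53.4 |
| oak | 4.00 | 0.9 | 85.9 |
| oak | 8.00 | 2.3 | 82.2 |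
| oak | 12.0 | 3.9 | 79.5 |
| oak | 15.0 | 4.9 | 78.2 |
| oak | 20.0 | 7.3 | 75.7 |
| oak | 25.0 | 8.7 | 73.2 |

(readings scatter by 0.3 percentage points)

- which of the two ends with the longer chains by the average number of monomer units in a chain (chains begun, living or dead) ("neither" if they lie within 10%) (red / amber / neither)
- average number of monomer units in a chain (chains begun, living or dead) at the end, red
- average number of monomer units in a chain (chains begun, living or dead) at the end, amber

- the average divides the monomer in chains by the number of chains begun, living and dead together
- the numbers in the tables scatter with a standard deviation of 0.3 percentage points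
- the earlier runs do not show the number of chains; that part of a forecast is a guess

- Take what stands as free monomer and as monomer in chains away from the charge at 25.0 min: the elm run is short by 0.280 M and the oak run by 0.326 M, although their monomer charges were 0.68 M and 1.8 M, so the missing amount tracks the 0.30 M of protic impurity, and I read it as each impurity removing one free monomer.
- The red flask's 1.20 M is then its margin, the charged c(free monomer) minus the charged c(protic impurity), the monomer that outlasts this quench, while the amber flask's margin is 0.200 M; in both, by their charges, the protic impurity is the limiting reagent of the quench.
- Turn the question round: length is monomer in chains over chains begun, so if each flask put the same share of its margin into chains, amber could end longer only with its chains begun down by a factor beyond 6.00, and since both hold 15 mM of initiator I see no ground for that, though the number of chains is a guess; my own reckoning is red, ahead by about that factor.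
- The forecast says red, with 16.5 against 2.8, on the ground that “impurity consumes monomer about 1:1”.
- The flask gives red, with 18.4 against 4.16, a factor of 4.42, which is less than the 6.00 of my reckoning.

    free monomer + living end → monomer in chains + living end, rate k1*[living end]*[free monomer] (k = 0.401 M⁻¹ min⁻¹)
    free monomer + initiator → living end + monomer in chains (k = 0.0869 M⁻¹ min⁻¹)
    free monomer → uncatalysed product (k = 4.28 × 10⁻⁴ min⁻¹)
    2 initiator → spent initiator (k = 0.375 M⁻¹ min⁻¹)
    protic impurity + free monomer → quenched substrate (k = 0.221 M⁻¹ min⁻¹)

- At the end of the red flask, free monomer, monomer in chains and uncatalysed product together come to 1.20 M against its margin of 1.20 M; in the amber flask, with 5.85% of its impurity still there, they come to 0.218 M against 0.200 M. The neighbouring flask, amber with 0.12 M of free monomer, has a margin of −0.180 M, so free monomer takes the limiting place in the quench. It ends with 64% of its charged protic impurity left, quenched substrate at 89.0% of its charged free monomer, and an average of 1.43 monomer units in a chain.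

The readings are simulated with constants of no real substance, and the scatter is random.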